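**Retrosynthetic overview**
1. 11 ⇐ 10 ⇐ 9: global debenzylation, then inversion of C2'' only. The inversion runs through a p‑quinone methide, which only the free 4‑hydroxyphenyl half can form.
2. 9 ⇐ 8: both pyranone rings are cut at once at O1–C2 and O1''–C2''. One chiral catalyst closes both rings of an acyclic 2,3‑diaroyl‑1,4‑diarylbutadiene and sets all four stereocentres (homochiral halves, both rings cis).
3. 8 ⇐ 4 + 5 + 6: C2=C3 and C2''=C3'' come from two successive aldol condensations on one C4 linchpin. This makes the dimer unsymmetrical without a cross‑coupling.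
4. 4 ⇐ 1 + 2: the C3–C3'' bond is bought as the CH2–CH2 bond of succinyl chloride (double Friedel–Crafts acylation, then selective benzylation).
5. Ring order: the four benzene rings are purchased, and the two pyranone rings form together in step 4.

Assumption 1: flavanone numbering is used, with unprimed locants for the 4‑methoxyphenyl half (unit 1) and doubly primed locants for the 4‑hydroxyphenyl half (unit 2); the given SMILES reads (2S,3S,2''R,3''S), so unit 1 is 2,3‑cis and unit 2 is 2'',3''‑trans.
Assumption 2: the quinidine‑series thiourea is taken to give the 2S sense; if a model chalcone shows the opposite sense, the quinine‑series pseudo‑enantiomer is used with nothing else changed.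

**Step 1**
Reactants: 1 phloroglucinol (2.1 equiv); 2 succinyl chloride
Product: 3 1,4-bis(2,4,6-trihydroxyphenyl)butane-1,4-dione
Conditions: AlCl3 (8 equiv), CH2Cl2–PhNO2, 0 → 40 °C; ice/aq. HCl
Reagents that add atoms: none
Why: Double Friedel–Crafts acylation, in which each acyl chloride end C‑acylates one very electron‑rich phloroglucinol and the new ketone deactivates that ring against a second acylation; no stereocentre is formed.

**Step 2**
Reactants: 3 1,4-bis(2,4,6-trihydroxyphenyl)butane-1,4-dione
Product: 4 1,4-bis[2,4-bis(benzyloxy)-6-hydroxyphenyl]butane-1,4-dione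
Conditions: BnBr (4.2 equiv), K2CO3 (4.4 equiv), DMF, 25 °C
Reagents that add atoms: benzyl bromide, BrCc1ccccc1
Why: Williamson etherification, in which the para OH and one ortho OH of each ring are alkylated while the last ortho OH stays hydrogen‑bonded to the ketone and remains free as the later ring‑closing nucleophile; no stereocentre is formed.

**Step 3**
Reactants: 4 1,4-bis[2,4-bis(benzyloxy)-6-hydroxyphenyl]butane-1,4-dione; 5 4-methoxybenzaldehyde; 6 4-(benzyloxy)benzaldehyde
Product: 8 (2E,3E)-2-[4-(benzyloxy)benzylidene]-3-(4-methoxybenzylidene)-1,4-bis[2,4-bis(benzyloxy)-6-hydroxyphenyl]butane-1,4-dione, via mono-chalcone 7 (not isolated)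
Conditions: KOH (50% aq., 12 equiv), EtOH–THF, 0 → 25 °C, dark, Ar; 5 (1.0 equiv) over 6 h; then 6 (1.5 equiv), 48 h; pour into ice‑cold 1 M HCl; crystallise
Reagents that add atoms: none
Why: Sequential double Claisen–Schmidt condensation (aldol, then E1cB), in which strong base keeps both 2'‑hydroxychalcone units open as phenoxides, slow addition of one equivalent of 5 gives mainly 7, and its more hindered methylene then condenses with 6 to give the thermodynamic E,E diene; no stereocentre is formed.

**Step 4 (key step)**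
Reactants: 8 (2E,3E)-bis-chalcone
Product: 9 (2S,3S,2''S,3''S)-5,5'',7,7''-tetrakis(benzyloxy)-2''-[4-(benzyloxy)phenyl]-2-(4-methoxyphenyl)-[3,3''-bichromane]-4,4''-dione (both rings 2,3-cis)
Conditions: 1-[3,5-bis(trifluoromethyl)phenyl]-3-[(9R)-6'-methoxycinchonan-9-yl]thiourea (20 mol%), toluene, 4 Å MS, −25 °C, 72–96 h; cold filtration through acid‑washed silica
Reagents that add atoms: none
Why: Proposed new method: a two‑directional asymmetric intramolecular oxa‑Michael addition in which the quinuclidine nitrogen deprotonates each chelated 2'‑OH while the thiourea binds the adjacent aroyl C=O, so both phenoxides attack their own arylidene carbon in the same absolute sense (C2 and C2'' both S); each resulting 2‑aryl‑2H‑chromen‑4‑olate holds its aryl group pseudo‑axial to avoid allylic strain with the C3 substituent and is protonated on the face away from that aryl group, which leaves the C3–C3'' bond cis to it (3S and 3''S); because the same catalyst acts twice, the minor sense is diverted into a separable (2S,2''R)‑type diastereomer (Horeau amplification); the closest known reaction types are the cinchona‑thiourea‑catalysed enantioselective cyclisation of 2'‑hydroxychalcones and of their alpha‑substituted alkylidene beta‑keto ester analogues to flavanones, and the anti‑to‑aryl capture of such enolates by electrophiles.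

**Step 5**
Reactants: 9 pentabenzyl all-cis biflavanone
Product: 11 (2S,3S,2''R,3''S)-5,5'',7,7''-tetrahydroxy-2''-(4-hydroxyphenyl)-2-(4-methoxyphenyl)-[3,3''-bichromane]-4,4''-dione (target CNP0196568.4), via all-cis pentaol 10 (not isolated)
Conditions: H2 (1 atm), Pd/C (10 wt%), EtOAc–MeOH, 0 → 20 °C; filter under Ar; NaHCO3/Na2CO3 buffer (pH 9)–MeOH, 30 °C, HPLC control; partition at pH 5; reversed‑phase chromatography
Reagents that add atoms: none
Why: Proposed new method: neutral hydrogenolysis of the five benzyl ethers is standard, and the new part is a site‑selective stereo‑inversion in which, at pH 9, both 7‑OH groups are ionised (lowering C3–H and C3''–H acidity and blocking E1cB opening) and only unit 2 has a 4‑phenolate that can expel O1'' to give a p‑quinone methide with C3''–H untouched, so 1,6‑oxa‑re‑addition equilibrates C2'' alone to the favoured 2'',3''‑trans ring (S → R) while the 4‑methoxyphenyl ring stays cis; the closest known reaction type is the base‑induced racemisation of 4'‑hydroxyflavanones through quinone methide/chalcone forms under conditions where 4'‑methoxyflavanones keep their configuration.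

**Compound list**
1 | phloroglucinol | Oc1cc(O)cc(O)c1 | starting material
2 | succinyl chloride | O=C(Cl)CCC(=O)Cl | starting material
3 | 1,4-bis(2,4,6-trihydroxyphenyl)butane-1,4-dione | O=C(CCC(=O)c1c(O)cc(O)cc1O)c1c(O)cc(O)cc1O | intermediate
4 | 1,4-bis[2,4-bis(benzyloxy)-6-hydroxyphenyl]butane-1,4-dione | O=C(CCC(=O)c1c(O)cc(OCc2ccccc2)cc1OCc1ccccc1)c1c(O)cc(OCc2ccccc2)cc1OCc1ccccc1 | intermediate
5 | 4-methoxybenzaldehyde | COc1ccc(C=O)cc1 | starting material
6 | 4-(benzyloxy)benzaldehyde | O=Cc1ccc(OCc2ccccc2)cc1 | starting material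
7 | (E)-2-(4-methoxybenzylidene)-1,4-bis[2,4-bis(benzyloxy)-6-hydroxyphenyl]butane-1,4-dione (mono-chalcone, not isolated) | O=C(c1c(O)cc(OCc2ccccc2)cc1OCc1ccccc1)/C(=C/c1ccc(OC)cc1)CC(=O)c1c(O)cc(OCc2ccccc2)cc1OCc1ccccc1 | intermediate
8 | (2E,3E)-2-[4-(benzyloxy)benzylidene]-3-(4-methoxybenzylidene)-1,4-bis[2,4-bis(benzyloxy)-6-hydroxyphenyl]butane-1,4-dione | O=C(c1c(O)cc(OCc2ccccc2)cc1OCc1ccccc1)/C(=C/c1ccc(OC)cc1)/C(=C\c1ccc(OCc2ccccc2)cc1)C(=O)c1c(O)cc(OCc2ccccc2)cc1OCc1ccccc1 | intermediate
9 | (2S,3S,2''S,3''S)-pentabenzyl biflavanone, both rings cis | COc1ccc([C@H]2Oc3cc(OCc4ccccc4)cc(OCc4ccccc4)c3C(=O)[C@H]2[C@@H]2C(=O)c3c(OCc4ccccc4)cc(OCc4ccccc4)cc3O[C@@H]2c2ccc(OCc3ccccc3)cc2)cc1 | intermediate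
10 | (2S,3S,2''S,3''S)-pentaol, both rings cis (not isolated) | COc1ccc([C@H]2Oc3cc(O)cc(O)c3C(=O)[C@H]2[C@@H]2C(=O)c3c(O)cc(O)cc3O[C@@H]2c2ccc(O)cc2)cc1 | intermediate
11 | (2S,3S,2''R,3''S)-biflavanone CNP0196568.4 | COc1ccc([C@H]2Oc3cc(O)cc(O)c3C(=O)[C@H]2[C@@H]2C(=O)c3c(O)cc(O)cc3O[C@H]2c2ccc(O)cc2)cc1 | target

**Totals**
Total steps: 5. Longest linear sequence: 5 (1 → 3 → 4 → 8 → 9 → 11).

**Three steps most likely to fail**

Step 4. The risks are low reactivity of the hindered diene, insufficient enantiocontrol, and loss of the cis‑selective protonation.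
- The fallback sets out from 8 and returns at 9. Stereochemistry is brought in by reduction instead of by C–O bond formation.
- Compound 8 is cyclised oxidatively (I2 10 mol%, DMSO, 110 °C). Both rings still close together, giving the unsymmetrical pentabenzyl 3,3''-biflavone F3.
- Copper hydride made from Cu(OAc)2, DTBM-SEGPHOS (the ligand enantiomer that furnishes 9, fixed on a model flavone) and (EtO)2MeSiH in toluene delivers hydride to C2 and C2'' under ligand control.
- The bis(enol silane) is protonated at −78 °C (Bu4NF/AcOH) on the face away from the aryl groups. This amounts to a syn addition of H2 to each ring and gives 9.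

Step 5. The risks are poor site selectivity of the inversion, drift at C3 or C3'' through the chalcone form, and hydrogenolysis of the C2–O1 bond.
- The fallback sets out from 4 and returns at 11. The inversion is moved to a protected, aprotic stage.
- Compound 4 is condensed as in step 3 with 5 and then with commercial 4-(allyloxy)benzaldehyde. This gives the allyl-protected bis-chalcone F4.
- F4 is cyclised with the step 4 catalyst to the allyl-protected all-cis biflavanone F5.
- Pd(PPh3)4 and morpholine in THF free the single phenol, giving the all-cis tetrabenzyl monophenol F6.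
- DBU (10 mol%) in CH2Cl2 at 0 °C opens only this unit through the quinone methide and re‑closes it, giving the cis/trans tetrabenzyl monophenol F7.
- F7 can be purified and checked by J(2'',3''). Hydrogenolysis (H2, Pd/C) then gives 11 directly.

Step 3. The risks are a statistical mixture of the three bis‑arylidene products and a sluggish second condensation.
- The fallback sets out from 4 and returns at 8.
- Compound 4 is persilylated (Me3SiOTf, Et3N, CH2Cl2, 0 °C) to the tetrakis(trimethylsilyl) bis(silyloxy)diene F1.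
- The conjugated bis(silyloxy)diene is a much better nucleophile than the isolated enol silane left after the first addition.
- A Mukaiyama aldol with 5 (1.0 equiv, BF3·OEt2, −78 °C), followed by 6 in the same flask and a desilylating work‑up, therefore gives the unsymmetrical bis-aldol F2 as a diastereomer mixture.
- Double E1cB dehydration of F2 (KOH, EtOH, 0 °C) returns to 8.

**Further compounds**
F1 | step 3 | (1Z,3Z)-1,4-bis[2,4-bis(benzyloxy)-6-(trimethylsilyloxy)phenyl]-1,4-bis(trimethylsilyloxy)buta-1,3-diene | C[Si](C)(C)O/C(c1c(O[Si](C)(C)C)cc(OCc2ccccc2)cc1OCc1ccccc1)=C\C=C(/O[Si](C)(C)C)c1c(O[Si](C)(C)C)cc(OCc2ccccc2)cc1OCc1ccccc1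
F2 | step 3 | 2-{[4-(benzyloxy)phenyl](hydroxy)methyl}-3-[hydroxy(4-methoxyphenyl)methyl]-1,4-bis[2,4-bis(benzyloxy)-6-hydroxyphenyl]butane-1,4-dione (diastereomer mixture) | O=C(c1c(O)cc(OCc2ccccc2)cc1OCc1ccccc1)C(C(O)c1ccc(OC)cc1)C(C(O)c1ccc(OCc2ccccc2)cc1)C(=O)c1c(O)cc(OCc2ccccc2)cc1OCc1ccccc1
F3 | step 4 | 5,5'',7,7''-tetrakis(benzyloxy)-2''-[4-(benzyloxy)phenyl]-2-(4-methoxyphenyl)-[3,3''-bichromene]-4,4''-dione | COc1ccc(cc1)c1oc2cc(OCc3ccccc3)cc(OCc3ccccc3)c2c(=O)c1c1c(oc2cc(OCc3ccccc3)cc(OCc3ccccc3)c2c1=O)c1ccc(OCc2ccccc2)cc1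
F4 | step 5 | (2E,3E)-2-[4-(allyloxy)benzylidene]-3-(4-methoxybenzylidene)-1,4-bis[2,4-bis(benzyloxy)-6-hydroxyphenyl]butane-1,4-dione | O=C(c1c(O)cc(OCc2ccccc2)cc1OCc1ccccc1)/C(=C/c1ccc(OC)cc1)/C(=C\c1ccc(OCC=C)cc1)C(=O)c1c(O)cc(OCc2ccccc2)cc1OCc1ccccc1
F5 | step 5 | (2S,3S,2''S,3''S)-2''-[4-(allyloxy)phenyl]-5,5'',7,7''-tetrakis(benzyloxy)-2-(4-methoxyphenyl)-[3,3''-bichromane]-4,4''-dione | COc1ccc([C@H]2Oc3cc(OCc4ccccc4)cc(OCc4ccccc4)c3C(=O)[C@H]2[C@@H]2C(=O)c3c(OCc4ccccc4)cc(OCc4ccccc4)cc3O[C@@H]2c2ccc(OCC=C)cc2)cc1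
F6 | step 5 | (2S,3S,2''S,3''S)-5,5'',7,7''-tetrakis(benzyloxy)-2''-(4-hydroxyphenyl)-2-(4-methoxyphenyl)-[3,3''-bichromane]-4,4''-dione | COc1ccc([C@H]2Oc3cc(OCc4ccccc4)cc(OCc4ccccc4)c3C(=O)[C@H]2[C@@H]2C(=O)c3c(OCc4ccccc4)cc(OCc4ccccc4)cc3O[C@@H]2c2ccc(O)cc2)cc1
F7 | step 5 | (2S,3S,2''R,3''S)-5,5'',7,7''-tetrakis(benzyloxy)-2''-(4-hydroxyphenyl)-2-(4-methoxyphenyl)-[3,3''-bichromane]-4,4''-dione | COc1ccc([C@H]2Oc3cc(OCc4ccccc4)cc(OCc4ccccc4)c3C(=O)[C@H]2[C@@H]2C(=O)c3c(OCc4ccccc4)cc(OCc4ccccc4)cc3O[C@H]2c2ccc(O)cc2)cc1
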